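In the theta run, 41.7 % of the substrate had gone in by 2.50 h, yet 34.1 % stood as substrate, so you can watch the feed being consumed as it enters. The question is what that means for north-west and west.

common to all: substrate 0.31 M (fed, over 6.0 h)

| run | first nucleophile | solid second nucleophile | temperature | remark | time |
|---|---|---|---|---|---|
| epsilon | 1.2 equiv | 0.75 equiv | 48 °C | run made earlier |  |
| theta | 1.2 equiv | 3 equiv | 64 °C | run made earlier |  |
| north-west | 1.20 equiv | 1.50 equiv | 40 °C |  | 6.0 h |
| west | 1.20 equiv | 1.50 equiv | 70 °C |  | 6.0 h |

- epsilon (time / h: target / %, substrate / %): 1.33: 0, 21.9; 3.00: 1.0, 48.7; 4.00: 2.1, 64.3; 6.00: 4.4, 94.3; 8.00: 7.6, 90.5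
- theta (time / h: target / %, substrate / %): 0.200: 0.6, 3.1; 0.667: 0.8, 10.3; 1.00: 1.3, 15.4; 1.50: 2.1, 22.7; 2.50: 5.0, 34.1

(standard deviation of a reading: 0.3 percentage points)

- which flask leads in amount of target, in percent of the substrate charged ("all alike" within 1.5 percentage points) (north-west / west / all alike)
- how much target is there at the end, in percent of the substrate charged: north-west
- how much target is there at the end, in percent of the substrate charged: west

- the numbers in the tables scatter with a standard deviation of 0.3 percentage points
- at the start none of the solid second nucleophile is in solution
- percentages count the whole charge, also what has not yet gone in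

Follow the rate and the fraction left. At the start, substrate climbs at the feed rate, 0.167 /h of the charge. If it is lost by first-order decay with constant k, the climb is slowed by the factor exp(−kt) at time t. Averaged over a dose of length t, the fraction of what was fed that is left is (1 − exp(−x))/x, with x = kt. For small x this is close to exp(−x/2).

Read that way, the theta run gives k = 0.160 /h and the epsilon run at 6.00 h gives 0.0196 /h. The solid loading differs between them as well, but I assign the whole ratio to temperature and spread it evenly per degree. That gives 0.353 /h at 70 °C and 0.00683 /h at 40 °C.

West's dosing number x, its loss constant times the dosing time, is 2.12. So I estimate that by the end of the dose in west the climb has slowed to 12.0 % of the feed, with 41.5 % left. By the same estimate north-west has x = 0.0410 and keeps 98.0 %. At the same two readings, target stands at 66.1 % of the substrate lost in theta and 77.2 % in epsilon, both figures carrying the scatter of the readings. Taking the nearer run for each flask, I reckon 38.6 % for west and 1.56 % for north-west.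

The forecast, holding that “substrate simply accumulates and reacts slowly”, names west, with 3.5 % for north-west and 28 % for west. My west figure is higher and my north-west figure lower, but the order is the same.

The flasks give west as the leader, with 32.7 % in west and 1.46 % in north-west.

    first nucleophile + intermediate → target (k = 8.00 /M/min, Ea = 73.0 kJ/mol)
    intermediate → solvolysis product (k = 1.90 /min, Ea = 101 kJ/mol)
    substrate → intermediate (k = 0.00590 /min, Ea = 118 kJ/mol)
    solid second nucleophile ⇌ second nucleophile, rate k4*(cs4 - [second nucleophile]) while solid is left; crystals form when [second nucleophile] > cs4 (solubility = 0.0990 M, k = 0.0480 /min)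
    second nucleophile + intermediate → other capture product (k = 1.20 /M/min, Ea = 49.0 kJ/mol)
    (constants at 70 °C)

The forecast's west figure is off by 4.7 percentage points, far less than the gap of 31 points between the flasks. At the end of west, solvolysis product stands at 24.3 % beside the target. West's x of 2.12 gives 41.5 % left, and the flask holds 41.5 %. The neighbour, west with 3.00 equiv of first nucleophile, has the same temperature and dose, and it too holds 41 % of substrate, while its target reaches 45.2 %.

The numbers in the tables were computed for substances that don't exist, noise included.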